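The numbers in the tables were generated by integration for an exercise, and the scatter is random.

- 16.2% is the share of the epsilon charge that the coupling partner can carry into intermediate, because the first step takes one of each and less coupling partner is charged than starting material; it is the limiting reagent there.

common to all: second reagent 1.04 M

|  | starting material | coupling partner | protic impurity | remark | time |
|---|---|---|---|---|---|
| red | 0.0064 M | 0.13 M | 0.078 M | run made earlier |  |
| ochre | 0.53 M | 0.13 M | 0.078 M | run made earlier |  |
| gamma | 0.010 M | 0.130 M | 0.0780 M |  | 80 min |
| eta | 0.030 M | 0.130 M | 0.0780 M |  | 80 min |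
| zeta | 0.080 M | 0.130 M | 0.0780 M |  | 80 min |
| theta | 0.25 M | 0.130 M | 0.0780 M |  | 80 min |
| epsilon | 0.80 M | 0.130 M | 0.0780 M |  | 80 min |

| run | time / min | intermediate / % | product / % |
|---|---|---|---|
| red | 3.00 | 55.6 | 4.4 |
| red | 5.00 | 67.8 | 10.6 |
| red | 8.00 | 69.9 | 20.7 |
| red | 12.0 | 62.2 | 34.1 |
| red | 15.0 | 55.7 | 42.5 |
| red | 25.0 | 34.9 | 64.2 |
| red | 40.0 | 17.3 | 81.9 |
| ochre | 2.00 | 20.3 | 0.5 |
| ochre | 6.00 | 18.5 | 4.7 |
| ochre | 12.0 | 13.8 | 10.6 |
| ochre | 15.0 | 12.7 | 11.7 |
| ochre | 25.0 | 8.5 | 16.2 |
| ochre | 30.0 | 6.3 | 16.9 |
| ochre | 40.0 | 4.7 | 19.8 |

(each reading ± 0.5 percentage points)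

- the numbers in the tables scatter with a standard deviation of 0.5 percentage points
- steps thought possible: starting material + coupling partner -> intermediate; second reagent + intermediate -> product; starting material + protic impurity -> quenched substrate
- "hardly changes" means that all values lie within two and a half points (for a concentration: within two and a half percent of the largest)

- [intermediate] at the end for gamma, eta, zeta, theta, epsilon, in this order
- the course of these numbers from the first flask to the last (rises, then falls / hardly changes / falls, then rises / rises all the way / falls all the way)

- Ochre shows this cap as a reading: intermediate plus product stand at 24.5% of the charge at 40.0 min, and its coupling partner allows 24.5%.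
- Red gives two rates. After 3.00 min, 60.0% of the starting material has reacted, which with the coupling partner nearly constant reads as 2.35 L mol⁻¹ min⁻¹ for the first step. The tail of the intermediate in red falls at 0.0468 min⁻¹.
- The quantity carried forward is the mean wait, the average time a unit of the minority species spends before the first step takes it: the natural log of majority charge over majority minus minority charge, divided by the first constant times the minority charge. Theta's wait is 2.40 min, and epsilon's is 0.581 min, shorter than theta's.
- The second step uses up second reagent, so in theta and epsilon it loses 12.5% of its charge. Solving that step, the late share of the minority still intermediate is one minus this loss, times the exponential of minus the slowed rate 0.0409 min⁻¹ times the time less the wait.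
- By this reckoning theta keeps 1.90% of its charge, or 0.00475 M, and epsilon 0.551%, or 0.00441 M. Both flasks are charged with the same coupling partner, but epsilon's wait is shorter, so in this reckoning its intermediate starts to decay earlier and ends lower.
- Zeta, reckoned the same way, keeps 3.63% of its charge, or 0.00291 M, below theta. Gamma and eta are charged with less starting material than zeta, so this reckoning commits to a row that rises, then falls.
- The forecast differs at the far end: it has 2.800 × 10⁻⁴ M, 8.500 × 10⁻⁴ M, 0.0024 M, 0.0038 M and 0.007 M, a row that rises all the way, in its words “So the values rise all the way”.

    starting material + coupling partner → intermediate (k = 0.0410 L mol⁻¹ s⁻¹)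
    second reagent + intermediate → product (k = 7.70 × 10⁻⁴ L mol⁻¹ s⁻¹)
    starting material + protic impurity → quenched substrate (k = 8.10 × 10⁻⁴ L mol⁻¹ s⁻¹)

- The flask gives 2.57 × 10⁻⁴ M, 8.24 × 10⁻⁴ M, 0.00270 M, 0.00440 M and 0.00405 M, so the row rises, then falls. Theta ends with its second reagent at 87.9% of its charge and its intermediate at 1.76% of its charge, against the reckoned 1.90%. Gamma's wait is 3.41 min, which gives a share of 2.85%, and gamma holds 2.57% of its charge at 80.0 min.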